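**Retrosynthetic overview**
- The plan rests on indenone C3: it carries ring B with two ortho oxygens and is bonded to ring A carbon C3a, which has an ortho oxygen (C4) and a para methoxy group (C6). A cation at C3 is therefore unusually stable, and a C3–OMe bond next to a C7a alkyne can be ionised on demand.
- The five-membered ring (C1, C2, C3, C3a, C7a) is the only ring built. It is closed by gold-catalysed carboalkoxylation of a benzhydryl methyl ether onto a diarylalkyne (C1–O and C2–C3 formed), followed by DDQ/water oxidation to the indenone and BCl3 debenzylation.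
- The gold precursor is cut at the alkyne: Sonogashira coupling of a ring A–B terminal alkyne with a ring C–D aryl iodide.
- The ring A–B alkyne comes from 2-bromo-4,6-dimethoxybenzaldehyde (ortho demethylation, benzylation, silylalkyne coupling) and lithiated orcinol dibenzyl ether, with MeI quench and desilylation.
- The ring C–D iodide comes from SNAr of a ring D phenol on 2-chloro-5-methoxy-3-nitrobenzaldehyde, then CHO to OBn (Dakin, benzylation) and NO2 to iodine (reduction, Sandmeyer).

Key step: step 16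

Remark on the chemistry: compounds 21 to 25 carry one stereocentre and are racemic; their SMILES show one enantiomer. The centre becomes trigonal in step 17, and the target has no stereocentre.

**Step 1**
Reactants: 1 2-hydroxy-5-methoxybenzaldehyde
Product: 2 2-hydroxy-5-methoxy-3-nitrobenzaldehyde
Conditions: HNO3 (65%), AcOH, 10–15 °C
Reagents that add atoms: nitric acid O[N+](=O)[O-]
Why: Electrophilic aromatic nitration; the phenol directs to its only free ortho position (its para position holds the methoxy group), and the formyl group tempers the ring against oxidation.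

**Step 2**
Reactants: 2 2-hydroxy-5-methoxy-3-nitrobenzaldehyde
Product: 4 2-chloro-5-methoxy-3-nitrobenzaldehyde, via aryloxymethyleneiminium chloride 3 (not isolated)
Conditions: (COCl)2, DMF, 0 °C; then 2, 70 °C
Reagents that add atoms: oxalyl chloride O=C(Cl)C(=O)Cl
Why: Vilsmeier-type chlorodehydroxylation, a known way to turn nitro-activated phenols into aryl chlorides: the acidic phenol is O-formiminylated and chloride displaces the aryloxy-iminium group by SNAr, the ortho nitro and ortho formyl groups stabilising the Meisenheimer complex.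

**Step 3**
Reactants: 5 methyl 2,6-dihydroxy-4-methylbenzoate
Product: 6 methyl 2-(benzyloxy)-6-hydroxy-4-methylbenzoate
Conditions: BnBr (1.0 equiv), K2CO3, acetone, reflux
Reagents that add atoms: benzyl bromide BrCc1ccccc1
Why: Williamson mono-etherification; after the first benzylation the remaining phenol is held in a hydrogen bond to the ester carbonyl and should react much more slowly, so one equivalent of BnBr stops at the mono-ether.

**Step 4**
Reactants: 4 2-chloro-5-methoxy-3-nitrobenzaldehyde; 6 methyl 2-(benzyloxy)-6-hydroxy-4-methylbenzoate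
Product: 7 methyl 2-(benzyloxy)-6-(2-formyl-4-methoxy-6-nitrophenoxy)-4-methylbenzoate
Conditions: K2CO3, DMF, 60 °C
Reagents that add atoms: none
Why: SNAr; the chloride flanked by ortho nitro and ortho formyl groups is displaced by the phenoxide of 6 through a Meisenheimer complex, which is what allows a diaryl ether with three ortho substituents around the oxygen to form.

**Step 5**
Reactants: 7 methyl 2-(benzyloxy)-6-(2-formyl-4-methoxy-6-nitrophenoxy)-4-methylbenzoate
Product: 9 methyl 2-(benzyloxy)-6-(2-hydroxy-4-methoxy-6-nitrophenoxy)-4-methylbenzoate, via aryl formate 8 (not isolated)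
Conditions: mCPBA, CH2Cl2, rt to 40 °C; then Et3N (cat.), MeOH, rt
Reagents that add atoms: 3-chloroperoxybenzoic acid O=C(OO)c1cccc(Cl)c1
Why: Dakin-type Baeyer–Villiger oxidation; the peracid adds to the aldehyde and the aryl carbon, which is ortho to the aryloxy donor, migrates to oxygen to give the formate, which mild methanolysis cleaves without touching the hindered methyl benzoate.

**Step 6**
Reactants: 9 methyl 2-(benzyloxy)-6-(2-hydroxy-4-methoxy-6-nitrophenoxy)-4-methylbenzoate
Product: 10 methyl 2-(benzyloxy)-6-[2-(benzyloxy)-4-methoxy-6-nitrophenoxy]-4-methylbenzoate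
Conditions: BnBr, K2CO3, DMF, rt
Reagents that add atoms: benzyl bromide BrCc1ccccc1
Why: Williamson etherification of the phenol; mild base at room temperature should outrun any Smiles-type aryl migration and leaves the hindered ester intact.

**Step 7**
Reactants: 10 methyl 2-(benzyloxy)-6-[2-(benzyloxy)-4-methoxy-6-nitrophenoxy]-4-methylbenzoate
Product: 11 methyl 2-[2-amino-6-(benzyloxy)-4-methoxyphenoxy]-6-(benzyloxy)-4-methylbenzoate
Conditions: Fe powder, NH4Cl, EtOH/H2O, 60 °C
Reagents that add atoms: none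
Why: Béchamp-type metal reduction of the nitro group under near-neutral conditions, which spares the benzyl ethers that hydrogenation would remove and is mild enough that the amine should not lactamise onto the hindered ester.

**Step 8**
Reactants: 11 methyl 2-[2-amino-6-(benzyloxy)-4-methoxyphenoxy]-6-(benzyloxy)-4-methylbenzoate
Product: 13 methyl 2-(benzyloxy)-6-[2-(benzyloxy)-6-iodo-4-methoxyphenoxy]-4-methylbenzoate, via arenediazonium tosylate 12 (not isolated)
Conditions: TsOH·H2O, NaNO2, KI, MeCN/H2O, 10 °C to rt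
Reagents that add atoms: potassium iodide [K+].[I-]
Why: Sandmeyer-type diazotisation–iodination; the diazonium salt forms in an organic-soluble acid medium and iodide converts it to the aryl iodide faster than the aryl radical can cyclise onto ring D.

**Step 9**
Reactants: 14 2-bromo-4,6-dimethoxybenzaldehyde
Product: 15 2-bromo-6-hydroxy-4-methoxybenzaldehyde
Conditions: BCl3, CH2Cl2, −78 to 0 °C; aq. work-up
Reagents that add atoms: none
Why: Chelation-controlled Lewis acid demethylation; BCl3 binds the aldehyde oxygen and cleaves only the ortho methoxy group through a six-membered boron chelate, so the para methoxy group should survive.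

**Step 10**
Reactants: 15 2-bromo-6-hydroxy-4-methoxybenzaldehyde
Product: 16 2-(benzyloxy)-6-bromo-4-methoxybenzaldehyde
Conditions: BnBr, K2CO3, DMF, rt
Reagents that add atoms: benzyl bromide BrCc1ccccc1
Why: Williamson etherification of an acidic, chelated salicylaldehyde-type phenol.

**Step 11**
Reactants: 16 2-(benzyloxy)-6-bromo-4-methoxybenzaldehyde
Product: 17 2-(benzyloxy)-4-methoxy-6-{[tri(propan-2-yl)silyl]ethynyl}benzaldehyde
Conditions: (Ph3P)2PdCl2 (cat.), CuI (cat.), ethynyltri(propan-2-yl)silane, Et3N, THF, 60 °C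
Reagents that add atoms: ethynyltri(propan-2-yl)silane C#C[Si](C(C)C)(C(C)C)C(C)C
Why: Sonogashira coupling; oxidative addition of zerovalent palladium into the C–Br bond is helped by the ortho formyl group, and the bulky silyl group is chosen to survive the organolithium and alkoxide chemistry of step 13.

**Step 12**
Reactants: 18 orcinol (5-methylbenzene-1,3-diol)
Product: 19 1,3-bis(benzyloxy)-5-methylbenzene
Conditions: BnBr (2.2 equiv), K2CO3, DMF, 60 °C
Reagents that add atoms: benzyl bromide BrCc1ccccc1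
Why: Double Williamson etherification of both phenols.

**Step 13**
Reactants: 19 1,3-bis(benzyloxy)-5-methylbenzene; 17 2-(benzyloxy)-4-methoxy-6-{[tri(propan-2-yl)silyl]ethynyl}benzaldehyde
Product: 22 rac-{[3-(benzyloxy)-2-{[2,6-bis(benzyloxy)-4-methylphenyl](methoxy)methyl}-5-methoxyphenyl]ethynyl}tri(propan-2-yl)silane, via aryllithium 20 (not isolated), via lithium alkoxide 21 (not isolated)
Conditions: n-BuLi, THF, 0 °C to rt (19 in slight excess); then 17, −78 °C; then MeI, DMPU, −78 °C to rt
Reagents that add atoms: iodomethane CI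
Why: Directed ortho-metalation between the two benzyloxy groups gives the aryllithium, its 1,2-addition to the aldehyde gives the lithium alkoxide, and Williamson O-methylation in the same flask gives the benzhydryl methyl ether; the new stereocentre forms without control as a racemate and is removed in step 17.

**Step 14**
Reactants: 22 rac-{[3-(benzyloxy)-2-{[2,6-bis(benzyloxy)-4-methylphenyl](methoxy)methyl}-5-methoxyphenyl]ethynyl}tri(propan-2-yl)silane
Product: 23 rac-1-(benzyloxy)-2-{[2,6-bis(benzyloxy)-4-methylphenyl](methoxy)methyl}-3-ethynyl-5-methoxybenzene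
Conditions: Bu4NF, THF, 0 °C
Reagents that add atoms: none
Why: Fluoride-induced protodesilylation of the alkynylsilane; the molecule holds no group that is sensitive to fluoride or mild base.

**Step 15**
Reactants: 23 rac-1-(benzyloxy)-2-{[2,6-bis(benzyloxy)-4-methylphenyl](methoxy)methyl}-3-ethynyl-5-methoxybenzene; 13 methyl 2-(benzyloxy)-6-[2-(benzyloxy)-6-iodo-4-methoxyphenoxy]-4-methylbenzoate
Product: 24 rac-methyl 2-(benzyloxy)-6-{2-(benzyloxy)-6-[(3-(benzyloxy)-2-{[2,6-bis(benzyloxy)-4-methylphenyl](methoxy)methyl}-5-methoxyphenyl)ethynyl]-4-methoxyphenoxy}-4-methylbenzoate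
Conditions: Pd(PPh3)4 (cat.), CuI (cat.), Et3N, THF, rt to 45 °C, degassed
Reagents that add atoms: none
Why: Sonogashira coupling in which the aryl iodide undergoes oxidative addition near room temperature despite its ortho aryloxy group, while the benzhydryl ether and the ester are inert.

**Step 16**
Reactants: 24 rac-methyl 2-(benzyloxy)-6-{2-(benzyloxy)-6-[(3-(benzyloxy)-2-{[2,6-bis(benzyloxy)-4-methylphenyl](methoxy)methyl}-5-methoxyphenyl)ethynyl]-4-methoxyphenoxy}-4-methylbenzoate
Product: 25 rac-methyl 2-(benzyloxy)-6-{2-(benzyloxy)-6-[7-(benzyloxy)-1-(2,6-bis(benzyloxy)-4-methylphenyl)-3,5-dimethoxy-1H-inden-2-yl]-4-methoxyphenoxy}-4-methylbenzoate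
Conditions: [(4-CF3C6H4)3P]AuCl (5 mol%), AgSbF6 (5 mol%), 4 Å MS, CH2Cl2, rt
Reagents that add atoms: none
Why: Cationic monovalent gold, freed from chloride by AgSbF6, binds the alkyne and the benzhydryl methoxy oxygen attacks the alkyne carbon attached to ring A, which forms the future C1–O bond and a five-membered oxonium ion with an exocyclic vinylgold unit; the benzylic C–O bond then ionises, because the C3 cation is held by ring B with two ortho oxygens and by ring A with its ortho C4 and para C6 oxygens, and the gold-bearing carbon of the resulting methyl enol ether (C2) captures the cation and releases the catalyst. The closest known reaction is the gold-catalysed intramolecular carboalkoxylation of ortho-alkynylbenzyl methyl ethers to indenyl ethers, applied here to a diarylalkyne. The oxygen attack is a 5-exo-dig closure of a transient heterocycle, and the lasting carbocycle (C1, C2, C3, C3a, C7a) closes by a 5-(enol-endo) attack of the enol ether carbon on the cation, both former alkyne carbons ending inside the ring. The C3 stereocentre arises from a planar cation in a racemic substrate, so no element controls it and none is needed, since step 17 makes C3 trigonal. The selectivity that matters is attack at the proximal rather than the distal alkyne carbon: the aryloxy group of ring C polarises the alkyne toward 6-endo attack, but the 6-endo oxonium ion could only close a four-membered ring after ionisation, so it should revert and the material should drain through the 5-exo channel, provided that water is excluded and the counter-ion is non-nucleophilic.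

**Step 17**
Reactants: 25 rac-methyl 2-(benzyloxy)-6-{2-(benzyloxy)-6-[7-(benzyloxy)-1-(2,6-bis(benzyloxy)-4-methylphenyl)-3,5-dimethoxy-1H-inden-2-yl]-4-methoxyphenoxy}-4-methylbenzoate
Product: 26 methyl 2-(benzyloxy)-6-{2-(benzyloxy)-6-[4-(benzyloxy)-3-(2,6-bis(benzyloxy)-4-methylphenyl)-6-methoxy-1-oxo-1H-inden-2-yl]-4-methoxyphenoxy}-4-methylbenzoate
Conditions: DDQ, CH2Cl2/H2O (10:1), 0 °C to rt
Reagents that add atoms: water O
Why: DDQ oxidation of an enol ether, as in the conversion of dienol methyl ethers to dienones: hydride abstraction from the doubly benzylic, allylic C3–H gives a 1-methoxyindenylium (vinylogous oxocarbenium) ion, water adds at C1, and loss of methanol gives the indenone, with C3 becoming trigonal.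

**Step 18**
Reactants: 26 methyl 2-(benzyloxy)-6-{2-(benzyloxy)-6-[4-(benzyloxy)-3-(2,6-bis(benzyloxy)-4-methylphenyl)-6-methoxy-1-oxo-1H-inden-2-yl]-4-methoxyphenoxy}-4-methylbenzoate
Product: 27 Ascomindone B
Conditions: BCl3, C6HMe5, CH2Cl2, −78 °C; aq. work-up
Reagents that add atoms: none
Why: Lewis acid debenzylation with pentamethylbenzene as a non-basic benzyl cation scavenger should cleave the five aryl benzyl ethers at −78 °C, while the aryl methyl ethers, the methyl ester, the diaryl ether and the indenone double bond (which hydrogenolysis would endanger) survive.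

**Compound list**
1 | 2-hydroxy-5-methoxybenzaldehyde | COc1ccc(O)c(C=O)c1 | starting material
2 | 2-hydroxy-5-methoxy-3-nitrobenzaldehyde | COc1cc(C=O)c(O)c([N+](=O)[O-])c1 | intermediate
3 | [(2-formyl-4-methoxy-6-nitrophenoxy)methylidene]dimethylammonium chloride (formed in the flask) | COc1cc(C=O)c(OC=[N+](C)C)c([N+](=O)[O-])c1.[Cl-] | intermediate
4 | 2-chloro-5-methoxy-3-nitrobenzaldehyde | COc1cc(C=O)c(Cl)c([N+](=O)[O-])c1 | intermediate
5 | methyl 2,6-dihydroxy-4-methylbenzoate | COC(=O)c1c(O)cc(C)cc1O | starting material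
6 | methyl 2-(benzyloxy)-6-hydroxy-4-methylbenzoate | COC(=O)c1c(O)cc(C)cc1OCc1ccccc1 | intermediate
7 | methyl 2-(benzyloxy)-6-(2-formyl-4-methoxy-6-nitrophenoxy)-4-methylbenzoate | COC(=O)c1c(OCc2ccccc2)cc(C)cc1Oc1c(C=O)cc(OC)cc1[N+](=O)[O-] | intermediate
8 | methyl 2-(benzyloxy)-6-[2-(formyloxy)-4-methoxy-6-nitrophenoxy]-4-methylbenzoate (formed in the flask) | COC(=O)c1c(OCc2ccccc2)cc(C)cc1Oc1c(OC=O)cc(OC)cc1[N+](=O)[O-] | intermediate
9 | methyl 2-(benzyloxy)-6-(2-hydroxy-4-methoxy-6-nitrophenoxy)-4-methylbenzoate | COC(=O)c1c(OCc2ccccc2)cc(C)cc1Oc1c(O)cc(OC)cc1[N+](=O)[O-] | intermediate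
10 | methyl 2-(benzyloxy)-6-[2-(benzyloxy)-4-methoxy-6-nitrophenoxy]-4-methylbenzoate | COC(=O)c1c(OCc2ccccc2)cc(C)cc1Oc1c(OCc2ccccc2)cc(OC)cc1[N+](=O)[O-] | intermediate
11 | methyl 2-[2-amino-6-(benzyloxy)-4-methoxyphenoxy]-6-(benzyloxy)-4-methylbenzoate | COC(=O)c1c(OCc2ccccc2)cc(C)cc1Oc1c(OCc2ccccc2)cc(OC)cc1N | intermediate
12 | 3-(benzyloxy)-2-[3-(benzyloxy)-2-(methoxycarbonyl)-5-methylphenoxy]-5-methoxybenzenediazonium 4-methylbenzenesulfonate (formed in the flask) | COC(=O)c1c(OCc2ccccc2)cc(C)cc1Oc1c(OCc2ccccc2)cc(OC)cc1[N+]#N.Cc1ccc(S(=O)(=O)[O-])cc1 | intermediate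
13 | methyl 2-(benzyloxy)-6-[2-(benzyloxy)-6-iodo-4-methoxyphenoxy]-4-methylbenzoate | COC(=O)c1c(OCc2ccccc2)cc(C)cc1Oc1c(OCc2ccccc2)cc(OC)cc1I | intermediate
14 | 2-bromo-4,6-dimethoxybenzaldehyde | COc1cc(Br)c(C=O)c(OC)c1 | starting material
15 | 2-bromo-6-hydroxy-4-methoxybenzaldehyde | COc1cc(O)c(C=O)c(Br)c1 | intermediate
16 | 2-(benzyloxy)-6-bromo-4-methoxybenzaldehyde | COc1cc(Br)c(C=O)c(OCc2ccccc2)c1 | intermediate
17 | 2-(benzyloxy)-4-methoxy-6-{[tri(propan-2-yl)silyl]ethynyl}benzaldehyde | COc1cc(OCc2ccccc2)c(C=O)c(C#C[Si](C(C)C)(C(C)C)C(C)C)c1 | intermediate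
18 | orcinol (5-methylbenzene-1,3-diol) | Cc1cc(O)cc(O)c1 | starting material
19 | 1,3-bis(benzyloxy)-5-methylbenzene | Cc1cc(OCc2ccccc2)cc(OCc2ccccc2)c1 | intermediate
20 | [2,6-bis(benzyloxy)-4-methylphenyl]lithium (formed in the flask) | [Li]c1c(OCc2ccccc2)cc(C)cc1OCc1ccccc1 | intermediate
21 | rac-lithium [2,6-bis(benzyloxy)-4-methylphenyl][2-(benzyloxy)-4-methoxy-6-{[tri(propan-2-yl)silyl]ethynyl}phenyl]methanolate (formed in the flask; one enantiomer drawn) | [Li+].[O-][C@H](c1c(OCc2ccccc2)cc(C)cc1OCc1ccccc1)c1c(OCc2ccccc2)cc(OC)cc1C#C[Si](C(C)C)(C(C)C)C(C)C | intermediate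
22 | rac-{[3-(benzyloxy)-2-{[2,6-bis(benzyloxy)-4-methylphenyl](methoxy)methyl}-5-methoxyphenyl]ethynyl}tri(propan-2-yl)silane (one enantiomer drawn) | CO[C@H](c1c(OCc2ccccc2)cc(C)cc1OCc1ccccc1)c1c(OCc2ccccc2)cc(OC)cc1C#C[Si](C(C)C)(C(C)C)C(C)C | intermediate
23 | rac-1-(benzyloxy)-2-{[2,6-bis(benzyloxy)-4-methylphenyl](methoxy)methyl}-3-ethynyl-5-methoxybenzene (one enantiomer drawn) | CO[C@H](c1c(OCc2ccccc2)cc(C)cc1OCc1ccccc1)c1c(OCc2ccccc2)cc(OC)cc1C#C | intermediate
24 | rac-methyl 2-(benzyloxy)-6-{2-(benzyloxy)-6-[(3-(benzyloxy)-2-{[2,6-bis(benzyloxy)-4-methylphenyl](methoxy)methyl}-5-methoxyphenyl)ethynyl]-4-methoxyphenoxy}-4-methylbenzoate (one enantiomer drawn) | CO[C@H](c1c(OCc2ccccc2)cc(C)cc1OCc1ccccc1)c1c(OCc2ccccc2)cc(OC)cc1C#Cc1cc(OC)cc(OCc2ccccc2)c1Oc1cc(C)cc(OCc2ccccc2)c1C(=O)OC | intermediate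
25 | rac-methyl 2-(benzyloxy)-6-{2-(benzyloxy)-6-[7-(benzyloxy)-1-(2,6-bis(benzyloxy)-4-methylphenyl)-3,5-dimethoxy-1H-inden-2-yl]-4-methoxyphenoxy}-4-methylbenzoate (one enantiomer drawn) | COC1=C(c2cc(OC)cc(OCc3ccccc3)c2Oc2cc(C)cc(OCc3ccccc3)c2C(=O)OC)[C@H](c2c(OCc3ccccc3)cc(C)cc2OCc2ccccc2)c2c(OCc3ccccc3)cc(OC)cc12 | intermediate
26 | methyl 2-(benzyloxy)-6-{2-(benzyloxy)-6-[4-(benzyloxy)-3-(2,6-bis(benzyloxy)-4-methylphenyl)-6-methoxy-1-oxo-1H-inden-2-yl]-4-methoxyphenoxy}-4-methylbenzoate | COC(=O)c1c(OCc2ccccc2)cc(C)cc1Oc1c(OCc2ccccc2)cc(OC)cc1C1=C(c2c(OCc3ccccc3)cc(C)cc2OCc2ccccc2)c2c(OCc3ccccc3)cc(OC)cc2C1=O | intermediate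
27 | Ascomindone B (methyl 2-{2-[3-(2,6-dihydroxy-4-methylphenyl)-4-hydroxy-6-methoxy-1-oxo-1H-inden-2-yl]-6-hydroxy-4-methoxyphenoxy}-6-hydroxy-4-methylbenzoate) | COC(=O)c1c(O)cc(C)cc1Oc1c(O)cc(OC)cc1C1=C(c2c(O)cc(C)cc2O)c2c(O)cc(OC)cc2C1=O | target

**Step count and risks**
Total step count: 18. Longest linear sequence: 11 steps (steps 1, 2, 4, 5, 6, 7, 8, 15, 16, 17, 18, from 2-hydroxy-5-methoxybenzaldehyde).

The three steps most likely to fail:

1. Step 16. The methoxy oxygen may add to the distal alkyne carbon, which the aryloxy group of ring C makes the more electrophilic one. An alkyne without an electron-withdrawing group may also turn over slowly, and the long-lived C3 cation may be intercepted (by traces of water or by a benzyloxy-arene) before C2 closes on it. The fallback removes the electronic bias by closing the ring before ring C is attached; it sets out from terminal alkyne 23 (with iodide 13 kept for later) and comes back at indenone 26. Under the same cationic gold catalyst a terminal arylalkyne can only be attacked at its internal carbon, so 23 should give rac-7-(benzyloxy)-1-[2,6-bis(benzyloxy)-4-methylphenyl]-3,5-dimethoxy-1H-indene F1. Hydrolysis of the enol ether (aq. HCl, THF, rt) should give rac-4-(benzyloxy)-3-[2,6-bis(benzyloxy)-4-methylphenyl]-6-methoxyindan-1-one F2. Palladium-catalysed ketone α-arylation with iodide 13 (Pd(OAc)2, XPhos, K3PO4, toluene, 90 °C) should then attach ring C at C2 and give the trans-2,3-diarylindan-1-one F3. Dehydrogenation with IBX in DMSO at 70 °C should give 26.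

2. Step 5. In the peracid adduct hydride may migrate instead of the aryl group, because the nitro group lowers the migratory aptitude of ring C and the aryloxy donor is shared with ring D; the aldehyde would then be over-oxidised to the benzoic acid. The fallback postpones the oxidation until the nitro group has been exchanged for iodine; it sets out from 7 and comes back at 13. Reduction (Fe, NH4Cl, EtOH/H2O, 60 °C) should give methyl 2-(2-amino-6-formyl-4-methoxyphenoxy)-6-(benzyloxy)-4-methylbenzoate F4, to be used at once. Diazotisation–iodination (TsOH·H2O, NaNO2, KI, MeCN/H2O) should pass through the 3-formyl-substituted arenediazonium tosylate F5 to methyl 2-(benzyloxy)-6-(2-formyl-6-iodo-4-methoxyphenoxy)-4-methylbenzoate F6. The Dakin-type oxidation is then run on this less electron-poor ring (mCPBA, CH2Cl2; then Et3N, MeOH) through methyl 2-(benzyloxy)-6-[2-(formyloxy)-6-iodo-4-methoxyphenoxy]-4-methylbenzoate F7 to methyl 2-(benzyloxy)-6-(2-hydroxy-6-iodo-4-methoxyphenoxy)-4-methylbenzoate F8. Benzylation (BnBr, K2CO3, DMF) gives 13.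

3. Step 17. Hydride abstraction from C3–H may be slow, since this hydrogen is walled in by the two benzyloxy groups of ring B and by the C4 benzyloxy group; forcing the reaction may lead to oxidative attack on the benzyl ethers and the electron-rich rings. The fallback replaces hydride abstraction by electrophilic selenenylation of the enol ether and a syn elimination; it sets out from 25 and comes back at 26. PhSeCl (THF, −78 °C, then water) should add to C2 from the face opposite ring B and give, after loss of the O-methyl group, rac-methyl 2-(benzyloxy)-6-{2-(benzyloxy)-6-[4-(benzyloxy)-3-(2,6-bis(benzyloxy)-4-methylphenyl)-6-methoxy-1-oxo-2-(phenylselanyl)indan-2-yl]-4-methoxyphenoxy}-4-methylbenzoate F9, with selenium cis to C3–H. Oxidation (H2O2, pyridine, CH2Cl2, 0 °C) should give the corresponding selenoxide F10, which eliminates by the syn pathway across C2–C3 to 26.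

**Further compounds**
F1 | step 16 | rac-7-(benzyloxy)-1-[2,6-bis(benzyloxy)-4-methylphenyl]-3,5-dimethoxy-1H-indene (one enantiomer drawn) | COC1=C[C@H](c2c(OCc3ccccc3)cc(C)cc2OCc2ccccc2)c2c(OCc3ccccc3)cc(OC)cc12
F2 | step 16 | rac-4-(benzyloxy)-3-[2,6-bis(benzyloxy)-4-methylphenyl]-6-methoxyindan-1-one (one enantiomer drawn) | O=C1C[C@H](c2c(OCc3ccccc3)cc(C)cc2OCc2ccccc2)c2c(OCc3ccccc3)cc(OC)cc12
F3 | step 16 | rac-methyl 2-(benzyloxy)-6-{2-(benzyloxy)-6-[trans-4-(benzyloxy)-3-(2,6-bis(benzyloxy)-4-methylphenyl)-6-methoxy-1-oxoindan-2-yl]-4-methoxyphenoxy}-4-methylbenzoate (one enantiomer drawn) | O=C1[C@@H](c2cc(OC)cc(OCc3ccccc3)c2Oc2cc(C)cc(OCc3ccccc3)c2C(=O)OC)[C@H](c2c(OCc3ccccc3)cc(C)cc2OCc2ccccc2)c2c(OCc3ccccc3)cc(OC)cc12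
F4 | step 5 | methyl 2-(2-amino-6-formyl-4-methoxyphenoxy)-6-(benzyloxy)-4-methylbenzoate | COC(=O)c1c(OCc2ccccc2)cc(C)cc1Oc1c(C=O)cc(OC)cc1N
F5 | step 5 | 2-[3-(benzyloxy)-2-(methoxycarbonyl)-5-methylphenoxy]-3-formyl-5-methoxybenzenediazonium 4-methylbenzenesulfonate | COC(=O)c1c(OCc2ccccc2)cc(C)cc1Oc1c(C=O)cc(OC)cc1[N+]#N.Cc1ccc(S(=O)(=O)[O-])cc1
F6 | step 5 | methyl 2-(benzyloxy)-6-(2-formyl-6-iodo-4-methoxyphenoxy)-4-methylbenzoate | COC(=O)c1c(OCc2ccccc2)cc(C)cc1Oc1c(C=O)cc(OC)cc1I
F7 | step 5 | methyl 2-(benzyloxy)-6-[2-(formyloxy)-6-iodo-4-methoxyphenoxy]-4-methylbenzoate | COC(=O)c1c(OCc2ccccc2)cc(C)cc1Oc1c(OC=O)cc(OC)cc1I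
F8 | step 5 | methyl 2-(benzyloxy)-6-(2-hydroxy-6-iodo-4-methoxyphenoxy)-4-methylbenzoate | COC(=O)c1c(OCc2ccccc2)cc(C)cc1Oc1c(O)cc(OC)cc1I
F9 | step 17 | rac-methyl 2-(benzyloxy)-6-{2-(benzyloxy)-6-[4-(benzyloxy)-3-(2,6-bis(benzyloxy)-4-methylphenyl)-6-methoxy-1-oxo-2-(phenylselanyl)indan-2-yl]-4-methoxyphenoxy}-4-methylbenzoate (selenium trans to ring B; one enantiomer drawn) | O=C1[C@@](c2cc(OC)cc(OCc3ccccc3)c2Oc2cc(C)cc(OCc3ccccc3)c2C(=O)OC)([Se]c2ccccc2)[C@H](c2c(OCc3ccccc3)cc(C)cc2OCc2ccccc2)c2c(OCc3ccccc3)cc(OC)cc12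
F10 | step 17 | selenoxide of F9 (mixture at selenium; formed in the flask) | O=C1[C@@](c2cc(OC)cc(OCc3ccccc3)c2Oc2cc(C)cc(OCc3ccccc3)c2C(=O)OC)([Se](=O)c2ccccc2)[C@H](c2c(OCc3ccccc3)cc(C)cc2OCc2ccccc2)c2c(OCc3ccccc3)cc(OC)cc12
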